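**Retrosynthetic overview**
- The strategy rests on the benzenoid ring C4a–C5–C6–C7–C8–C8a of the isochromanone: meta oxygens already differentiated (C6–OMe, C8–OH), C5–CH3, and the adjacent carbons C4a (bearing C4) and C8a (bearing C1). This is the pattern a 1,1,3-trioxygenated diene and an alkynoate give, so C5–C4a and C8–C8a are cut.
- The O2–C3 lactol ring is cut back to the C1 acid and a C3 ketone, carried as a dioxolane so that the C4 stereocentre, taken from the (S)-Roche ester, cannot enolise.
- The C3–CH2–O ester is made early by carboxylate alkylation of a chloromethyl ketone with 2,4-bis(benzyloxy)-3,5,6-trimethylbenzoic acid, itself made from methyl 2,4-dihydroxy-3,6-dimethylbenzoate.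
- Ring order: the right-hand arene is bought, the left arene is built in step 16, and the pyranone ring closes in step 18.

Key step: step 16

Assumption: the hemiketal carbon C3 equilibrates through the open keto acid, and the (3R) epimer (3-OH trans to 4-CH3, both pseudoaxial, keeping the anomeric effect and turning the C4 methyl away from the C5 methyl) is taken to be the thermodynamic one.

**Route**

Step 1
Reactants: 1 methyl 2,4-dihydroxy-3,6-dimethylbenzoate
Product: 2 methyl 5-bromo-2,4-dihydroxy-3,6-dimethylbenzoate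
Conditions: NBS (1.05 equiv), MeCN, 0 °C to rt
Reagents that add atoms: N-bromosuccinimide, O=C1CCC(=O)N1Br
Why: Electrophilic aromatic bromination can only occur at C5, the one free ring position, which is activated by the ortho hydroxyl.

Step 2
Reactants: 2 methyl 5-bromo-2,4-dihydroxy-3,6-dimethylbenzoate
Product: 3 methyl 2,4-bis(benzyloxy)-5-bromo-3,6-dimethylbenzoate
Conditions: BnBr (2.5 equiv), K2CO3, DMF, 60 °C
Reagents that add atoms: benzyl bromide, BrCc1ccccc1
Why: Williamson etherification in warm DMF should alkylate both phenols, including the one hydrogen-bonded to the ester, and the benzyl ethers leave later together with the benzyl ester.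

Step 3
Reactants: 3 methyl 2,4-bis(benzyloxy)-5-bromo-3,6-dimethylbenzoate
Product: 4 methyl 2,4-bis(benzyloxy)-3,5,6-trimethylbenzoate
Conditions: MeB(OH)2 (2 equiv), Pd(OAc)2 (5 mol%), SPhos (10 mol%), K3PO4, toluene/H2O, 100 °C
Reagents that add atoms: methylboronic acid, CB(O)O
Why: Suzuki–Miyaura methylation with a bulky electron-rich biarylphosphine should allow oxidative addition into the di-ortho-substituted, electron-rich aryl bromide, and the small methyl group transfers easily.

Step 4
Reactants: 4 methyl 2,4-bis(benzyloxy)-3,5,6-trimethylbenzoate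
Product: 5 2,4-bis(benzyloxy)-3,5,6-trimethylbenzoic acid
Conditions: KOH (10 equiv), DMSO/H2O 4:1, 100 °C; then aq. HCl to pH 2
Reagents that add atoms: potassium hydroxide, [K+].[OH-]
Why: Saponification of the di-ortho-substituted benzoate needs poorly solvated hydroxide in hot aqueous DMSO, which the benzyl ethers tolerate, and the protected phenols keep the resorcylic acid from decarboxylating.

Step 5
Reactants: 6 methyl (S)-3-hydroxy-2-methylpropanoate
Product: 7 methyl (S)-3-(tert-butyldiphenylsilyloxy)-2-methylpropanoate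
Conditions: TBDPSCl, imidazole, CH2Cl2, 0 °C to rt
Reagents that add atoms: tert-butyl(chloro)diphenylsilane, CC(C)(C)[Si](Cl)(c1ccccc1)c1ccccc1
Why: Silylation of the primary alcohol gives an ether that survives the later Lewis-acid ketalisation, and the stereocentre is not touched.

Step 6
Reactants: 7 methyl (S)-3-(tert-butyldiphenylsilyloxy)-2-methylpropanoate
Product: 8 (S)-3-(tert-butyldiphenylsilyloxy)-N-methoxy-N,2-dimethylpropanamide
Conditions: MeNH(OMe)·HCl (1.5 equiv), iPrMgCl (3 equiv), THF, −20 to 0 °C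
Reagents that add atoms: N,O-dimethylhydroxylamine hydrochloride, CNOC.Cl
Why: Aminolysis of the ester by the magnesium amide of N,O-dimethylhydroxylamine (Weinreb amide formation) runs at low temperature without epimerising the α-centre.

Step 7
Reactants: 8 (S)-3-(tert-butyldiphenylsilyloxy)-N-methoxy-N,2-dimethylpropanamide
Product: 9 (S)-4-(tert-butyldiphenylsilyloxy)-1-chloro-3-methylbutan-2-one
Conditions: ICH2Cl (1.6 equiv), MeLi·LiBr (1.5 equiv), THF, −78 °C; then aq. NH4Cl
Reagents that add atoms: chloroiodomethane, ClCI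
Why: Chloromethyllithium, formed in the flask by iodine–lithium exchange, adds once to the Weinreb amide (carbenoid homologation), and the ketone appears only on quench, so the α′ stereocentre is not exposed to base.

Step 8
Reactants: 9 (S)-4-(tert-butyldiphenylsilyloxy)-1-chloro-3-methylbutan-2-one; 5 2,4-bis(benzyloxy)-3,5,6-trimethylbenzoic acid
Product: 10 (S)-4-(tert-butyldiphenylsilyloxy)-3-methyl-2-oxobutyl 2,4-bis(benzyloxy)-3,5,6-trimethylbenzoate
Conditions: KHCO3 (1.5 equiv), NaI (cat.), DMF, rt
Reagents that add atoms: none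
Why: SN2 O-alkylation of the carboxylate by the very reactive α-chloro ketone forms the hindered aryl ester without acylation at the crowded carbonyl, and bicarbonate is too weak to enolise the ketone or eliminate the β-silyloxy group.

Step 9
Reactants: 10 (S)-4-(tert-butyldiphenylsilyloxy)-3-methyl-2-oxobutyl 2,4-bis(benzyloxy)-3,5,6-trimethylbenzoate
Product: 11 {2-[(S)-1-(tert-butyldiphenylsilyloxy)propan-2-yl]-1,3-dioxolan-2-yl}methyl 2,4-bis(benzyloxy)-3,5,6-trimethylbenzoate
Conditions: TMSOCH2CH2OTMS (3 equiv), TMSOTf (0.2 equiv), CH2Cl2, −78 to −20 °C; pyridine quench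
Reagents that add atoms: 1,2-bis(trimethylsilyloxy)ethane, C[Si](C)(C)OCCO[Si](C)(C)C
Why: Noyori ketalisation is aprotic and cold, so it should convert the ketone into the dioxolane without enolising the adjacent stereocentre or cleaving the silyl ether.

Step 10
Reactants: 11 {2-[(S)-1-(tert-butyldiphenylsilyloxy)propan-2-yl]-1,3-dioxolan-2-yl}methyl 2,4-bis(benzyloxy)-3,5,6-trimethylbenzoate
Product: 12 {2-[(S)-1-hydroxypropan-2-yl]-1,3-dioxolan-2-yl}methyl 2,4-bis(benzyloxy)-3,5,6-trimethylbenzoate
Conditions: TBAF (1.5 equiv), AcOH (1.5 equiv), THF, 0 °C to rt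
Reagents that add atoms: none
Why: Buffered fluoride desilylation frees the primary alcohol, and the di-ortho-substituted benzoate resists acyl migration and cleavage.

Step 11
Reactants: 12 {2-[(S)-1-hydroxypropan-2-yl]-1,3-dioxolan-2-yl}methyl 2,4-bis(benzyloxy)-3,5,6-trimethylbenzoate
Product: 13 {2-[(S)-1-oxopropan-2-yl]-1,3-dioxolan-2-yl}methyl 2,4-bis(benzyloxy)-3,5,6-trimethylbenzoate
Conditions: TEMPO (0.2 equiv), PhI(OAc)2 (1.2 equiv), CH2Cl2, rt; used crude
Reagents that add atoms: none
Why: Oxoammonium (TEMPO/BAIB) oxidation stops at the aldehyde under base-free conditions, so the α-stereocentre, whose only carbonyl neighbour is now the aldehyde, should be kept.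

Step 12
Reactants: 13 {2-[(S)-1-oxopropan-2-yl]-1,3-dioxolan-2-yl}methyl 2,4-bis(benzyloxy)-3,5,6-trimethylbenzoate
Product: 14 {2-[(S)-but-3-yn-2-yl]-1,3-dioxolan-2-yl}methyl 2,4-bis(benzyloxy)-3,5,6-trimethylbenzoate
Conditions: dimethyl (1-diazo-2-oxopropyl)phosphonate (1.5 equiv), K2CO3 (2 equiv), MeOH, 0 °C to rt
Reagents that add atoms: dimethyl (1-diazo-2-oxopropyl)phosphonate, CC(=O)C(=[N+]=[N-])P(=O)(OC)OC
Why: Ohira–Bestmann (Seyferth–Gilbert) homologation turns the aldehyde into the terminal alkyne under mild carbonate conditions, and the hindered aryl ester should not be methanolysed at this temperature.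

Step 13
Reactants: 14 {2-[(S)-but-3-yn-2-yl]-1,3-dioxolan-2-yl}methyl 2,4-bis(benzyloxy)-3,5,6-trimethylbenzoate
Product: 16 benzyl (S)-4-{2-[(2,4-bis(benzyloxy)-3,5,6-trimethylbenzoyloxy)methyl]-1,3-dioxolan-2-yl}pent-2-ynoate, via lithium acetylide 15 (not isolated)
Conditions: n-BuLi (1.05 equiv), THF, −78 °C; ClCO2Bn (1.3 equiv), −78 to −40 °C
Reagents that add atoms: benzyl chloroformate, O=C(Cl)OCc1ccccc1
Why: Deprotonation of the terminal alkyne is much faster than addition of n-BuLi to the di-ortho-substituted benzoate, and C-acylation of the acetylide by the chloroformate gives the ynoate with no base left to isomerise the propargylic centre.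

Step 14
Reactants: 17 methyl 3-oxopentanoate
Product: 18 methyl (E)-3-methoxypent-2-enoate
Conditions: HC(OMe)3 (1.5 equiv), H2SO4 (cat.), MeOH, rt; then distillation
Reagents that add atoms: trimethyl orthoformate, COC(OC)OC
Why: Acid-catalysed ketalisation with the orthoformate followed by loss of methanol on distillation gives the conjugated β-methoxy enoate (enol ether formation).

Step 15
Reactants: 18 methyl (E)-3-methoxypent-2-enoate
Product: 20 1,3-dimethoxy-1-trimethylsilyloxypenta-1,3-diene (E/Z mixture), via lithium dienolate 19 (not isolated)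
Conditions: LDA (1.1 equiv), THF, −78 °C; TMSCl (1.2 equiv), −78 °C to rt; filtered and concentrated under argon, used crude
Reagents that add atoms: chlorotrimethylsilane, C[Si](C)(C)Cl
Why: γ-Deprotonation of the vinylogous ester by LDA and O-silylation of the dienolate give the silyl ketene-acetal diene (Brassard-type diene synthesis).

Step 16
Reactants: 16 benzyl (S)-4-{2-[(2,4-bis(benzyloxy)-3,5,6-trimethylbenzoyloxy)methyl]-1,3-dioxolan-2-yl}pent-2-ynoate; 20 1,3-dimethoxy-1-trimethylsilyloxypenta-1,3-diene (E/Z mixture)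
Product: 23 benzyl 2-hydroxy-4-methoxy-5-methyl-6-[(S)-1-{2-[(2,4-bis(benzyloxy)-3,5,6-trimethylbenzoyloxy)methyl]-1,3-dioxolan-2-yl}ethyl]benzoate, via cyclohexa-1,4-diene cycloadduct 21 (not isolated), via aryl trimethylsilyl ether 22 (not isolated)
Conditions: 20 (4 equiv, in portions), toluene, 120 °C, sealed tube; then 0.5 M HCl, THF, 0 °C
Reagents that add atoms: none
Why: The electron-rich 1,1,3-trioxygenated diene 20 and the electron-poor ynoate 16 should combine in a normal-demand, strongly asynchronous Diels–Alder reaction in which the methyl-bearing diene terminus (future C5) bonds first to the β-carbon of the ynoate (future C4a) and the ketene-acetal carbon (future C8) then bonds to the α-carbon (future C8a), giving cyclohexa-1,4-diene 21. Adduct 21 aromatises by 1,4-elimination of methanol (the methoxy group on C8 and the hydrogen on C5) to the aryl silyl ether 22, and the cold acidic work-up cleaves the Si–O bond to leave the C8 phenol hydrogen-bonded to the benzyl ester. The closest known reaction type is the benzannulation of Brassard- and Chan-type silyloxy ketene-acetal dienes with acetylenic esters to give resorcylates. The benzene ring is closed by intermolecular [4+2] cycloaddition followed by eliminative aromatisation; no stereocentre is created, and the propargylic centre (C4) is safe because the medium is neutral and C3 is a ketal. The step needs regioselectivity, which the matched polarisation of the partners secures (donor oxygens on diene C1 and C3 against the ester on the alkyne), and loss of methanol in preference to silanol, which is the usual course for 1-methoxy-1-silyloxy dienes; only the diene isomer with the terminal methyl turned outward is expected to react, hence the excess.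

Step 17
Reactants: 23 benzyl 2-hydroxy-4-methoxy-5-methyl-6-[(S)-1-{2-[(2,4-bis(benzyloxy)-3,5,6-trimethylbenzoyloxy)methyl]-1,3-dioxolan-2-yl}ethyl]benzoate
Product: 24 2-hydroxy-4-methoxy-5-methyl-6-[(S)-1-{2-[(2,4-dihydroxy-3,5,6-trimethylbenzoyloxy)methyl]-1,3-dioxolan-2-yl}ethyl]benzoic acid
Conditions: H2 (1 atm), 10% Pd/C, EtOAc, rt
Reagents that add atoms: none
Why: Catalytic hydrogenolysis removes the benzyl ester and both aryl benzyl ethers in one operation, and the molecule holds no other reducible group or benzylic C–O bond.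

Step 18
Reactants: 24 2-hydroxy-4-methoxy-5-methyl-6-[(S)-1-{2-[(2,4-dihydroxy-3,5,6-trimethylbenzoyloxy)methyl]-1,3-dioxolan-2-yl}ethyl]benzoic acid
Product: 26 [(3R,4S)-3,8-dihydroxy-6-methoxy-4,5-dimethyl-1-oxo-3,4-dihydro-1H-isochromen-3-yl]methyl 2,4-dihydroxy-3,5,6-trimethylbenzoate (target), via open keto acid 25 (not isolated)
Conditions: 1 M aq. HCl/THF 1:3, rt to 40 °C
Reagents that add atoms: water, O
Why: Acid-catalysed ketal hydrolysis unmasks the C3 ketone, which the neighbouring carboxylic acid captures at once by 6-exo-trig addition to give the lactol, and the reversible closure should set C3 as the thermodynamic (3R) epimer while the short-lived ketone leaves little time for enolisation at C4.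

**Compound list**
1 | methyl 2,4-dihydroxy-3,6-dimethylbenzoate | COC(=O)c1c(C)cc(O)c(C)c1O | starting material
2 | methyl 5-bromo-2,4-dihydroxy-3,6-dimethylbenzoate | COC(=O)c1c(C)c(Br)c(O)c(C)c1O | intermediate
3 | methyl 2,4-bis(benzyloxy)-5-bromo-3,6-dimethylbenzoate | COC(=O)c1c(C)c(Br)c(OCc2ccccc2)c(C)c1OCc1ccccc1 | intermediate
4 | methyl 2,4-bis(benzyloxy)-3,5,6-trimethylbenzoate | COC(=O)c1c(C)c(C)c(OCc2ccccc2)c(C)c1OCc1ccccc1 | intermediate
5 | 2,4-bis(benzyloxy)-3,5,6-trimethylbenzoic acid | OC(=O)c1c(C)c(C)c(OCc2ccccc2)c(C)c1OCc1ccccc1 | intermediate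
6 | methyl (S)-3-hydroxy-2-methylpropanoate | OC[C@H](C)C(=O)OC | starting material
7 | methyl (S)-3-(tert-butyldiphenylsilyloxy)-2-methylpropanoate | COC(=O)[C@@H](C)CO[Si](c1ccccc1)(c1ccccc1)C(C)(C)C | intermediate
8 | (S)-3-(tert-butyldiphenylsilyloxy)-N-methoxy-N,2-dimethylpropanamide | CON(C)C(=O)[C@@H](C)CO[Si](c1ccccc1)(c1ccccc1)C(C)(C)C | intermediate
9 | (S)-4-(tert-butyldiphenylsilyloxy)-1-chloro-3-methylbutan-2-one | ClCC(=O)[C@@H](C)CO[Si](c1ccccc1)(c1ccccc1)C(C)(C)C | intermediate
10 | (S)-4-(tert-butyldiphenylsilyloxy)-3-methyl-2-oxobutyl 2,4-bis(benzyloxy)-3,5,6-trimethylbenzoate | O=C(OCC(=O)[C@@H](C)CO[Si](c1ccccc1)(c1ccccc1)C(C)(C)C)c1c(C)c(C)c(OCc2ccccc2)c(C)c1OCc1ccccc1 | intermediate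
11 | {2-[(S)-1-(tert-butyldiphenylsilyloxy)propan-2-yl]-1,3-dioxolan-2-yl}methyl 2,4-bis(benzyloxy)-3,5,6-trimethylbenzoate | O=C(OCC1(OCCO1)[C@@H](C)CO[Si](c2ccccc2)(c2ccccc2)C(C)(C)C)c1c(C)c(C)c(OCc2ccccc2)c(C)c1OCc1ccccc1 | intermediate
12 | {2-[(S)-1-hydroxypropan-2-yl]-1,3-dioxolan-2-yl}methyl 2,4-bis(benzyloxy)-3,5,6-trimethylbenzoate | O=C(OCC1(OCCO1)[C@@H](C)CO)c1c(C)c(C)c(OCc2ccccc2)c(C)c1OCc1ccccc1 | intermediate
13 | {2-[(S)-1-oxopropan-2-yl]-1,3-dioxolan-2-yl}methyl 2,4-bis(benzyloxy)-3,5,6-trimethylbenzoate | O=C(OCC1(OCCO1)[C@@H](C)C=O)c1c(C)c(C)c(OCc2ccccc2)c(C)c1OCc1ccccc1 | intermediate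
14 | {2-[(S)-but-3-yn-2-yl]-1,3-dioxolan-2-yl}methyl 2,4-bis(benzyloxy)-3,5,6-trimethylbenzoate | O=C(OCC1(OCCO1)[C@@H](C)C#C)c1c(C)c(C)c(OCc2ccccc2)c(C)c1OCc1ccccc1 | intermediate
15 | lithium acetylide of 14 | [Li]C#C[C@H](C)C1(COC(=O)c2c(C)c(C)c(OCc3ccccc3)c(C)c2OCc2ccccc2)OCCO1 | intermediate
16 | benzyl (S)-4-{2-[(2,4-bis(benzyloxy)-3,5,6-trimethylbenzoyloxy)methyl]-1,3-dioxolan-2-yl}pent-2-ynoate | O=C(OCc1ccccc1)C#C[C@H](C)C1(COC(=O)c2c(C)c(C)c(OCc3ccccc3)c(C)c2OCc2ccccc2)OCCO1 | intermediate
17 | methyl 3-oxopentanoate | CCC(=O)CC(=O)OC | starting material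
18 | methyl (E)-3-methoxypent-2-enoate | CC/C(OC)=C\C(=O)OC | intermediate
19 | lithium dienolate of 18 (lithium 1,3-dimethoxypenta-1,3-dien-1-olate) | CC=C(OC)C=C(OC)O[Li] | intermediate
20 | 1,3-dimethoxy-1-trimethylsilyloxypenta-1,3-diene (E/Z mixture) | CC=C(OC)C=C(OC)O[Si](C)(C)C | intermediate
21 | benzyl 4,6-dimethoxy-3-methyl-6-(trimethylsilyloxy)-2-[(S)-1-{2-[(2,4-bis(benzyloxy)-3,5,6-trimethylbenzoyloxy)methyl]-1,3-dioxolan-2-yl}ethyl]cyclohexa-1,4-diene-1-carboxylate (mixture at the two ring sp3 carbons) | COC1=CC(OC)(O[Si](C)(C)C)C(C(=O)OCc2ccccc2)=C([C@H](C)C2(COC(=O)c3c(C)c(C)c(OCc4ccccc4)c(C)c3OCc3ccccc3)OCCO2)C1C | intermediate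
22 | benzyl 4-methoxy-5-methyl-2-(trimethylsilyloxy)-6-[(S)-1-{2-[(2,4-bis(benzyloxy)-3,5,6-trimethylbenzoyloxy)methyl]-1,3-dioxolan-2-yl}ethyl]benzoate | COc1cc(O[Si](C)(C)C)c(C(=O)OCc2ccccc2)c([C@H](C)C2(COC(=O)c3c(C)c(C)c(OCc4ccccc4)c(C)c3OCc3ccccc3)OCCO2)c1C | intermediate
23 | benzyl 2-hydroxy-4-methoxy-5-methyl-6-[(S)-1-{2-[(2,4-bis(benzyloxy)-3,5,6-trimethylbenzoyloxy)methyl]-1,3-dioxolan-2-yl}ethyl]benzoate | COc1cc(O)c(C(=O)OCc2ccccc2)c([C@H](C)C2(COC(=O)c3c(C)c(C)c(OCc4ccccc4)c(C)c3OCc3ccccc3)OCCO2)c1C | intermediate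
24 | 2-hydroxy-4-methoxy-5-methyl-6-[(S)-1-{2-[(2,4-dihydroxy-3,5,6-trimethylbenzoyloxy)methyl]-1,3-dioxolan-2-yl}ethyl]benzoic acid | COc1cc(O)c(C(=O)O)c([C@H](C)C2(COC(=O)c3c(C)c(C)c(O)c(C)c3O)OCCO2)c1C | intermediate
25 | 2-hydroxy-4-methoxy-5-methyl-6-[(S)-4-(2,4-dihydroxy-3,5,6-trimethylbenzoyloxy)-3-oxobutan-2-yl]benzoic acid | COc1cc(O)c(C(=O)O)c([C@H](C)C(=O)COC(=O)c2c(C)c(C)c(O)c(C)c2O)c1C | intermediate
26 | [(3R,4S)-3,8-dihydroxy-6-methoxy-4,5-dimethyl-1-oxo-3,4-dihydro-1H-isochromen-3-yl]methyl 2,4-dihydroxy-3,5,6-trimethylbenzoate | COc1cc(O)c2c(c1C)[C@H](C)[C@](O)(COC(=O)c1c(C)c(C)c(O)c(C)c1O)OC2=O | target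

**Step count**
Total: 18 steps. Longest linear sequence: 13 steps (steps 1–4, 8–13, 16–18, from compound 1); the branch from the Roche ester 6 is 12 steps, and the diene branch is 2 steps.

**Steps most likely to fail**

Step 16. The cycloaddition may be too slow: the forming C5–C4a bond joins a methyl-bearing diene terminus to an alkyne carbon that carries a secondary centre next to a quaternary ketal, and meanwhile the diene can desilylate or decompose, or the adduct can lose silanol and give the C8 methyl ether. The fallback sets out from 16 and 17 and returns at 23. Methyl 3-oxopentanoate 17 would be silylated (TMSCl, Et3N) to methyl 3-(trimethylsilyloxy)pent-2-enoate F1, and LDA/TMSCl at −78 °C would convert this into the more nucleophilic 1-methoxy-1,3-bis(trimethylsilyloxy)penta-1,3-diene F2. Heating 16 with F2 in toluene and a cold acidic work-up should give benzyl 2,4-dihydroxy-5-methyl-6-[(S)-1-{2-[(2,4-bis(benzyloxy)-3,5,6-trimethylbenzoyloxy)methyl]-1,3-dioxolan-2-yl}ethyl]benzoate F3. Its 4-hydroxyl (C6–OH of the target) is the only one not held in the hydrogen bond to the ester, so MeI (1.1 equiv)/K2CO3 in acetone at rt should methylate it selectively and give 23.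

Step 12. The α-stereocentre of aldehyde 13 (future C4) may epimerise in methanolic carbonate before the alkyne is formed. The fallback sets out from 13 and returns at 16. A Corey–Fuchs sequence would replace steps 12 and 13: CBr4/PPh3 in CH2Cl2 at 0 °C should give, without base, {2-[(S)-4,4-dibromobut-3-en-2-yl]-1,3-dioxolan-2-yl}methyl 2,4-bis(benzyloxy)-3,5,6-trimethylbenzoate F4. n-BuLi (2.1 equiv) in THF at −78 °C would then generate acetylide 15 directly, and benzyl chloroformate would trap it in the same flask to give 16.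

Step 9. Ketalisation of the α′-branched, inductively deactivated α-acyloxy ketone may stall, and stronger Lewis-acid conditions invite loss of the silyl ether or participation of the ester carbonyl. The fallback sets out from 9 and returns at 11, inverting the order of events. The chloromethyl ketone 9 would be ketalised first under the same Noyori conditions to tert-butyl{(S)-2-[2-(chloromethyl)-1,3-dioxolan-2-yl]propoxy}diphenylsilane F5, which is smaller and has no neighbouring ester. The chloride would then be displaced by the caesium salt of acid 5 (Cs2CO3, NaI cat., DMF, 110 °C) to give 11; this neopentyl-type substitution is slow, but the heat is acceptable because the stereocentre now sits next to a ketal.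

**Further compounds**
F1 | step 16 | methyl 3-(trimethylsilyloxy)pent-2-enoate | CCC(O[Si](C)(C)C)=CC(=O)OC
F2 | step 16 | 1-methoxy-1,3-bis(trimethylsilyloxy)penta-1,3-diene | CC=C(O[Si](C)(C)C)C=C(OC)O[Si](C)(C)C
F3 | step 16 | benzyl 2,4-dihydroxy-5-methyl-6-[(S)-1-{2-[(2,4-bis(benzyloxy)-3,5,6-trimethylbenzoyloxy)methyl]-1,3-dioxolan-2-yl}ethyl]benzoate | Oc1cc(O)c(C(=O)OCc2ccccc2)c([C@H](C)C2(COC(=O)c3c(C)c(C)c(OCc4ccccc4)c(C)c3OCc3ccccc3)OCCO2)c1C
F4 | step 12 | {2-[(S)-4,4-dibromobut-3-en-2-yl]-1,3-dioxolan-2-yl}methyl 2,4-bis(benzyloxy)-3,5,6-trimethylbenzoate | BrC(Br)=C[C@H](C)C1(COC(=O)c2c(C)c(C)c(OCc3ccccc3)c(C)c2OCc2ccccc2)OCCO1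
F5 | step 9 | tert-butyl{(S)-2-[2-(chloromethyl)-1,3-dioxolan-2-yl]propoxy}diphenylsilane | ClCC1(OCCO1)[C@@H](C)CO[Si](c1ccccc1)(c1ccccc1)C(C)(C)C
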